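## Retrosynthetic overview

1. The C11–OOH group and the (E)-C9=C10 bond come from a last-step singlet-oxygen ene reaction on a C8 prenyl ketone (C–O).
2. The prenyl ketone comes from a C8 enal and a tertiary prenylboronate (the only C–C bond made), then allylic oxidation; the enal comes from the isopropenyl group by allylic chlorination and N-oxide oxidation.
3. Key step: the trans-2,3-diol is made by a one-pot borylative anti-dihydroxylation of the ring enone (two C–O bonds; C2 and C3 set).
4. The C6 ester comes from Mn(III) α′-acyloxylation of (R)-carvone with isovaleric acid (C–O; C6 set).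
5. No ring is formed: the cyclohexane ring and C5 come intact from (R)-carvone.

Convention used in the comments: ring locants as in carvone (C1 C=O, C2 C–Me, C3, C4 CH2, C5 bears the side chain, C6 bears the ester oxygen); side chain C7(=C14H2)–C8(=O)–C9=C10–C11(OOH).

## Route

**Step 1**
Reactants: 1 (R)-(−)-carvone; 2 3-methylbutanoic acid
Product: 3 (1S,6S)-3-methyl-2-oxo-6-(prop-1-en-2-yl)cyclohex-3-en-1-yl 3-methylbutanoate
Conditions: Mn(OAc)3·2H2O (2.5 equiv), 2 (10 equiv), benzene, reflux, Dean–Stark
Reagents that add atoms: none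
Why: Mn(III)-mediated α′-acyloxylation of an enone: the Mn(III) enolate on the C6 side transfers a carboxylate (isovalerate in large excess over acetate) to C6 anti to the C5 isopropenyl group, setting C6 (S) trans to C5; this diequatorial isomer is also the thermodynamic one, so cis material converges on brief Et3N treatment.

**Step 2**
Reactants: 3 the α′-acyloxy enone; 4 bis(pinacolato)diboron
Product: 7 (1S,3S,4R,6S)-3,4-dihydroxy-3-methyl-2-oxo-6-(prop-1-en-2-yl)cyclohexyl 3-methylbutanoate, via boron enolate 5 (not isolated), via boryloxy boryl ketone 6 (not isolated)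
Conditions: CuCl/Xantphos (5 mol%), NaOtBu (8 mol%), THF, rt; then DMDO (1.2 equiv, acetone), −78 → −30 °C; then NaBO3·4H2O, THF/H2O (pH 7), 0 °C
Reagents that add atoms: dimethyldioxirane CC1(C)OO1; sodium perborate [Na+].[Na+].O[B-]1(O)OO[B-](O)(O)OO1
Why: Proposed new method: formal anti-dihydroxylation of an enone in one pot — Cu–Bpin adds 1,4 to C3 by axial attack trans to the C5 isopropenyl group (as cuprates do on 5-substituted cyclohexenones) and, with no proton source, σ-bond metathesis with B2pin2 gives the O-boron enolate 5; DMDO epoxidises this electron-rich enol borate anti to the pseudo-axial C3–Bpin and the boryloxy epoxide opens with boryl shift (Rubottom-type) to 6, setting C2–O; perborate then turns C3–B into C3–OH with retention, so the two new C–O bonds are trans-diaxial; closest known reactions are Cu-catalysed β-borylation/oxidation of enones, borylative aldol trapping of the same boron enolates, and Rubottom oxidation of silyl enol ethers.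

**Step 3**
Reactants: 7 the keto diol ester
Product: 8 (1S,3S,4R,6S)-6-(3-chloroprop-1-en-2-yl)-3,4-dihydroxy-3-methyl-2-oxocyclohexyl 3-methylbutanoate
Conditions: Ca(OCl)2, CO2 (s), CH2Cl2/H2O, 0 °C
Reagents that add atoms: calcium hypochlorite [Ca+2].[O-]Cl.[O-]Cl
Why: Ene-type allylic chlorination with HOCl (precedented on carvone itself): the only C=C bond left is the electron-rich isopropenyl group, which takes Cl+ at the terminal carbon and loses a methyl proton to give the transposed 2-(chloromethyl)vinyl unit without touching a stereocentre.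

**Step 4**
Reactants: 8 the allylic chloride
Product: 9 (1S,3S,4R,6S)-3,4-dihydroxy-3-methyl-2-oxo-6-(3-oxoprop-1-en-2-yl)cyclohexyl 3-methylbutanoate
Conditions: NMO (4 equiv), NaI (0.2 equiv), NaHCO3, MeCN, 40 °C
Reagents that add atoms: N-methylmorpholine N-oxide C[N+]1([O-])CCOCC1
Why: Amine N-oxide oxidation of an activated halide (Ganem/Kornblum type): SN2 displacement of the allylic chloride (through the iodide) by the N-oxide oxygen and E2 loss of N-methylmorpholine give the 2-substituted acrolein under near-neutral conditions that spare the β-hydroxy ketone and the α-acyloxy ketone.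

**Step 5**
Reactants: 10 1-chloro-3-methylbut-2-ene; 11 magnesium; 12 2-isopropoxy-4,4,5,5-tetramethyl-1,3,2-dioxaborolane
Product: 14 2-(2-methylbut-3-en-2-yl)-4,4,5,5-tetramethyl-1,3,2-dioxaborolane, via prenylmagnesium chloride 13 (not isolated)
Conditions: Mg, THF, 0 °C (slow addition); then 12, −78 → 0 °C; aq. NH4Cl, kept cold
Reagents that add atoms: none
Why: Grignard formation then SE2′ (γ-selective) borylation: the allylic Grignard attacks boron through its more substituted terminus to give the tertiary α,α-dimethylallyl boronate, which as a pinacol ester resists 1,3-boratropic shift when kept cold.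

**Step 6**
Reactants: 9 the enal; 14 the tertiary allylboronate
Product: 16 (1S,3S,4R,6S)-3,4-dihydroxy-6-(3-hydroxy-6-methylhepta-1,5-dien-2-yl)-3-methyl-2-oxocyclohexyl 3-methylbutanoate, via pinacol borate ester 15 (not isolated)
Conditions: 14 (1.5 equiv), CH2Cl2, 4 Å MS, 0 °C → rt; aq. NaHCO3 work-up
Reagents that add atoms: none
Why: Allylboration of an aldehyde through a closed six-membered (Zimmerman–Traxler) transition state with allylic transposition: the tertiary boronate delivers the linear prenyl group, reacts only with the aldehyde in the presence of the ketone, ester and free diol, and the new C8 carbinol centre (epimer mixture) is removed in step 7.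

**Step 7**
Reactants: 16 the C8 allylic alcohol
Product: 17 (1S,3S,4R,6S)-3,4-dihydroxy-3-methyl-6-(6-methyl-3-oxohepta-1,5-dien-2-yl)-2-oxocyclohexyl 3-methylbutanoate
Conditions: activated MnO2 (20 equiv), CH2Cl2, rt
Reagents that add atoms: none
Why: Chemoselective MnO2 oxidation of an allylic alcohol: only the C8 carbinol (allylic to C7=C14) is oxidised, the saturated secondary C3–OH and tertiary C2–OH are inert, and the neutral conditions avoid migration of the β,γ-double bond into conjugation.

**Step 8**
Reactants: 17 the prenyl ketone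
Product: 18 (1S,3S,4R,6S)-6-[(4E)-6-hydroperoxy-6-methyl-3-oxohepta-1,4-dien-2-yl]-3,4-dihydroxy-3-methyl-2-oxocyclohexyl 3-methylbutanoate
Conditions: O2, TPP (1 mol%), CH2Cl2, white LED, −20 °C
Reagents that add atoms: dioxygen O=O
Why: Schenck ene reaction of singlet oxygen: 1O2 attacks only the electron-rich trisubstituted C10=C11 bond, and abstraction of a doubly activated (α-keto, allylic) C9–H places OOH on tertiary C11 and moves the double bond to C9=C10 with E geometry in conjugation with the C8 ketone, leaving the electron-poor C7=C14 bond and all ring stereocentres untouched.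

## Compound list

1 | (R)-(−)-carvone, (5R)-2-methyl-5-(prop-1-en-2-yl)cyclohex-2-en-1-one | C=C(C)[C@@H]1CC=C(C)C(=O)C1 | starting material
2 | 3-methylbutanoic acid (isovaleric acid) | CC(C)CC(=O)O | starting material
3 | (1S,6S)-3-methyl-2-oxo-6-(prop-1-en-2-yl)cyclohex-3-en-1-yl 3-methylbutanoate (acyloxy trans to isopropenyl) | C=C(C)[C@@H]1CC=C(C)C(=O)[C@H]1OC(=O)CC(C)C | intermediate
4 | bis(pinacolato)diboron | CC1(C)OB(OC1(C)C)B1OC(C)(C)C(C)(C)O1 | starting material
5 | (1S,4R,6S)-3-methyl-6-(prop-1-en-2-yl)-4-(4,4,5,5-tetramethyl-1,3,2-dioxaborolan-2-yl)-2-[(4,4,5,5-tetramethyl-1,3,2-dioxaborolan-2-yl)oxy]cyclohex-2-en-1-yl 3-methylbutanoate (boron enolate; C–B trans to isopropenyl) | C=C(C)[C@@H]1C[C@@H](B2OC(C)(C)C(C)(C)O2)C(C)=C(OB2OC(C)(C)C(C)(C)O2)[C@H]1OC(=O)CC(C)C | intermediate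
6 | (1S,3S,4R,6S)-3-methyl-2-oxo-6-(prop-1-en-2-yl)-4-(4,4,5,5-tetramethyl-1,3,2-dioxaborolan-2-yl)-3-[(4,4,5,5-tetramethyl-1,3,2-dioxaborolan-2-yl)oxy]cyclohexyl 3-methylbutanoate (C–O and C–B trans) | C=C(C)[C@@H]1C[C@@H](B2OC(C)(C)C(C)(C)O2)[C@](C)(OB2OC(C)(C)C(C)(C)O2)C(=O)[C@H]1OC(=O)CC(C)C | intermediate
7 | (1S,3S,4R,6S)-3,4-dihydroxy-3-methyl-2-oxo-6-(prop-1-en-2-yl)cyclohexyl 3-methylbutanoate | C=C(C)[C@@H]1C[C@@H](O)[C@](C)(O)C(=O)[C@H]1OC(=O)CC(C)C | intermediate
8 | (1S,3S,4R,6S)-6-(3-chloroprop-1-en-2-yl)-3,4-dihydroxy-3-methyl-2-oxocyclohexyl 3-methylbutanoate | C=C(CCl)[C@@H]1C[C@@H](O)[C@](C)(O)C(=O)[C@H]1OC(=O)CC(C)C | intermediate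
9 | (1S,3S,4R,6S)-3,4-dihydroxy-3-methyl-2-oxo-6-(3-oxoprop-1-en-2-yl)cyclohexyl 3-methylbutanoate | C=C(C=O)[C@@H]1C[C@@H](O)[C@](C)(O)C(=O)[C@H]1OC(=O)CC(C)C | intermediate
10 | 1-chloro-3-methylbut-2-ene (prenyl chloride) | CC(C)=CCCl | starting material
11 | magnesium | [Mg] | starting material
12 | 2-isopropoxy-4,4,5,5-tetramethyl-1,3,2-dioxaborolane | CC(C)OB1OC(C)(C)C(C)(C)O1 | starting material
13 | prenylmagnesium chloride | CC(C)=CC[Mg]Cl | intermediate
14 | 2-(2-methylbut-3-en-2-yl)-4,4,5,5-tetramethyl-1,3,2-dioxaborolane | C=CC(C)(C)B1OC(C)(C)C(C)(C)O1 | intermediate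
15 | (1S,3S,4R,6S)-3,4-dihydroxy-3-methyl-6-{6-methyl-3-[(4,4,5,5-tetramethyl-1,3,2-dioxaborolan-2-yl)oxy]hepta-1,5-dien-2-yl}-2-oxocyclohexyl 3-methylbutanoate (C8 epimer mixture) | C=C(C(OB2OC(C)(C)C(C)(C)O2)CC=C(C)C)[C@@H]1C[C@@H](O)[C@](C)(O)C(=O)[C@H]1OC(=O)CC(C)C | intermediate
16 | (1S,3S,4R,6S)-3,4-dihydroxy-6-(3-hydroxy-6-methylhepta-1,5-dien-2-yl)-3-methyl-2-oxocyclohexyl 3-methylbutanoate (C8 epimer mixture) | C=C(C(O)CC=C(C)C)[C@@H]1C[C@@H](O)[C@](C)(O)C(=O)[C@H]1OC(=O)CC(C)C | intermediate
17 | (1S,3S,4R,6S)-3,4-dihydroxy-3-methyl-6-(6-methyl-3-oxohepta-1,5-dien-2-yl)-2-oxocyclohexyl 3-methylbutanoate | C=C(C(=O)CC=C(C)C)[C@@H]1C[C@@H](O)[C@](C)(O)C(=O)[C@H]1OC(=O)CC(C)C | intermediate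
18 | (1S,3S,4R,6S)-6-[(4E)-6-hydroperoxy-6-methyl-3-oxohepta-1,4-dien-2-yl]-3,4-dihydroxy-3-methyl-2-oxocyclohexyl 3-methylbutanoate (CNP0239240.1) | C=C(C(=O)/C=C/C(C)(C)OO)[C@@H]1C[C@@H](O)[C@](C)(O)C(=O)[C@H]1OC(=O)CC(C)C | target

## Step count and risks

Total step count: 8 (seven on the main line plus one reagent preparation, step 5).
Longest linear sequence: 7 steps (1 → 3 → 7 → 8 → 9 → 16 → 17 → 18).

Three steps most likely to fail:

**Step 2 (proposed new method).** Risks are protonation of the boron enolate before oxygenation, anti-elimination of the vicinal C2–OBpin/C3–Bpin pair back to the enone, competing epoxidation of the isopropenyl group by DMDO, and ester cleavage during the perborate stage. The fallback uses known chemistry only; it sets out from 3 and comes back to the route at 7. Luche reduction of 3 (NaBH4, CeCl3·7H2O, MeOH, −78 °C; axial hydride delivery) gives the allylic alcohol (1S,2S,6S)-2-hydroxy-3-methyl-6-(prop-1-en-2-yl)cyclohex-3-en-1-yl 3-methylbutanoate F1, with the hydroxyl cis to the isopropenyl group. Hydroxyl-directed epoxidation (VO(acac)2, t-BuOOH, CH2Cl2, 0 °C) then places the oxirane on the same face and gives the epoxy alcohol (1R,2R,3S,4S,6S)-2-hydroxy-1-methyl-4-(prop-1-en-2-yl)-7-oxabicyclo[4.1.0]heptan-3-yl 3-methylbutanoate F2. Dess–Martin oxidation (NaHCO3, CH2Cl2) gives the cis-epoxy ketone (1S,3S,4S,6S)-1-methyl-2-oxo-4-(prop-1-en-2-yl)-7-oxabicyclo[4.1.0]heptan-3-yl 3-methylbutanoate F3. Dilute HClO4 in THF/H2O at 0 °C opens the oxirane at C3 with inversion (trans-diaxial opening) to give 7.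

**Step 6.** Risks are 1,3-boratropic isomerisation of 14 to the primary prenylboronate (which would give the branched reverse-prenyl adduct), slow addition of the hindered boronate, and loss of the reactive 2-substituted acrolein 9. The fallback sets out from 9 and comes back at 16, replacing allylboration by an acid-catalysed allyl transfer. The donor 2,3,3-trimethylpent-4-en-2-ol F4 is made from acetone and prenylmagnesium chloride 13 (γ-addition). With 9 and catalytic Sn(OTf)2 in CH2Cl2 at 0 °C it forms a hemiacetal and then an oxocarbenium ion, which undergoes 2-oxonia-Cope rearrangement; hydrolysis releases the linear prenyl carbinol 16.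

**Step 8.** Risks are competing hydrogen abstraction from the cis-methyl group (secondary C10 hydroperoxide with an isopropenyl end) and loss of the hydroperoxide on purification. The fallback sets out from 17 and comes back at 18, replacing the concerted singlet-oxygen ene reaction by a radical-chain hydroperoxidation with ground-state oxygen (N-hydroxyphthalimide 10 mol%, AIBN 5 mol%, O2 1 atm, MeCN, 50 °C). The phthalimide-N-oxyl radical abstracts the doubly activated C9–H, O2 is captured at the tertiary C11 terminus of the delocalised 1-acylallyl radical, and hydrogen transfer from the catalyst gives the conjugated (E)-hydroperoxide, as in the autoxidation of β,γ-unsaturated ketones to γ-hydroperoxy enones. No further compound is made on this way (F0).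

## Further compounds

F1 | step 2 | (1S,2S,6S)-2-hydroxy-3-methyl-6-(prop-1-en-2-yl)cyclohex-3-en-1-yl 3-methylbutanoate | C=C(C)[C@@H]1CC=C(C)[C@H](O)[C@H]1OC(=O)CC(C)C
F2 | step 2 | (1R,2R,3S,4S,6S)-2-hydroxy-1-methyl-4-(prop-1-en-2-yl)-7-oxabicyclo[4.1.0]heptan-3-yl 3-methylbutanoate | C=C(C)[C@@H]1C[C@@H]2O[C@]2(C)[C@H](O)[C@H]1OC(=O)CC(C)C
F3 | step 2 | (1S,3S,4S,6S)-1-methyl-2-oxo-4-(prop-1-en-2-yl)-7-oxabicyclo[4.1.0]heptan-3-yl 3-methylbutanoate | C=C(C)[C@@H]1C[C@@H]2O[C@]2(C)C(=O)[C@H]1OC(=O)CC(C)C
F4 | step 6 | 2,3,3-trimethylpent-4-en-2-ol | C=CC(C)(C)C(C)(C)O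
F0 | step 8 | none | none
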